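## The problem

Asperimide C (26) joins a 2,2-dimethylchroman-3-ol (arene ring A fused to pyran ring B), an NH maleimide (ring C) and a 4-hydroxyphenyl group (ring D). A single methylene links C7 of the chroman to C3' of the maleimide, and C4' carries ring D, so the central alkene is tetrasubstituted and unsymmetrical. The only stereocentre is the (S)-carbinol C3, lying between the quaternary C2 and the benzylic C4H2. No other stereogenic element can relay to it, so a reagent or catalyst must set it, and it is too remote to influence ring C. The fragile parts are the imide (opened by hydroxide; its flanking benzylic CH2 allows the alkene to migrate under base), the free phenol, and the tertiary alkyl aryl ether O1–C2 next to a carbinol, which can ionise at C2 under strong acid. The nitrogen is therefore best introduced late and both hydroxyl groups kept masked to the end. Ring A is 1,2,4-trisubstituted, with O1 and C4 ortho and the linking carbon para to C4a, which is the pattern of a 3,4-dioxygenated benzoate. The enabling feature is the C4H2–C3H(O) pair: a two-carbon unit between arene carbon C4a and the three-carbon C2 unit, with C3–O readable as C3–B. That is what a vinylboron ate complex delivers when an aryl electrophile and a migrating alkenyl group add across it.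

## Retrosynthesis

**26 ⇒ 25 ⇒ 24.** The target 26 is traced to its bis(methoxymethyl) ether 25, so that the phenol and the C3 carbinol are released together by dilute acid, which the imide tolerates. Cutting both C–N bonds of ring C leads to anhydride 24. This is preferred to carrying an N-protected imide, because nitrogen then needs no protecting group and enters from an ammonia equivalent at room temperature. The forward steps must spare two acetals and leave the alkene in the ring.

**24 ⇒ 22 ⇒ 15 + 17 + 18.** The anhydride comes from maleate 22, in which the bonds C3'–CH2 and C4'–C(aryl) are cut. Both are made in one flask by adding an arylcopper reagent (from bromide 17) across dimethyl acetylenedicarboxylate 18 and alkylating the resulting vinylcopper with benzylic bromide 15. Against a stepwise cross-coupling on a dihalomaleimide, this takes the four-carbon core from a cheap reagent, fixes the substituent positions by the order of addition, and needs no N-protection. The forward reaction needs syn addition and retentive alkylation; a stereochemical leak is tolerable, since ring closure to 24 funnels material to the cis-diacid.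

**15 ⇒ 14 ⇒ 13 ⇒ 12.** No skeletal bond is cut. Bromide 15 is traced through alcohol 14 and ester 13 to hydroxy ester 12. The ester carbon is the future linking CH2; carrying it as an ester from the start activates the arene for the key step and differentiates the two oxygens of the starting catechol. The carbinol is masked as a methoxymethyl ether, which survives hydride, organocopper and hydroxide, and leaves at the end together with the phenol acetal.

**12 ⇒ 10.** Ring B is opened at O1–C2, giving phenol 10 with a 1,1-disubstituted alkene. Cutting here, and not at C4–C4a or C3–C4, leaves a 6-exo Markovnikov closure of a phenol onto the tertiary alkene carbon, where regiochemistry is assured. The new C2 centre is not stereogenic once the metal is replaced by hydrogen. The forward step must avoid a free tertiary cation next to the carbinol, so a mercurinium ion is used instead of a protic acid.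

**10 ⇒ 9 ⇒ 8.** The C3–O bond is exchanged for C3–B (alcohol 9 from boronate 8, with retention), and the phenol is masked as a silyl ether. This places the stereocentre in a secondary allylic boronate, a class accessible by catalytic asymmetric synthesis.

**8 ⇒ 3 + 5 + 6 (through 7).** C4–C4a and C2–C3 are cut together: the vinyl group of vinyllithium 5 becomes C4–C3, isopropenylboronate 6 supplies C2 with both methyl carbons, and aryl triflate 3 supplies ring A. Neighbouring cuts are weaker. O1–C2 with C3–O (asymmetric epoxidation of a prenylarene) needs the prenyl group installed first. C3–C4 with O1–C2 (a quinone methide cycloaddition) has no close precedent. The chosen cut makes both C–C bonds flanking C3 and sets C3 in one catalytic step from three achiral components. It requires a halide-free ate complex 7, which is why 5 is made from tetravinylstannane 4 and not by halogen–lithium exchange.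

**3 ⇒ 2 ⇒ 1; 5 ⇒ 4; 17 ⇒ 16.** Triflate 3 is traced through hydroxy triflate 2 to methyl 3,4-dihydroxybenzoate 1, using the higher acidity of the 4-hydroxyl (para to the ester). Bromide 17 comes from 4-bromophenol 16.

## Roads not taken

**Alternative 1:** The cut is at the maleimide alkene C3'=C4', with sulfur inserted between the two carbons. The precursor is the N-(2,4-dimethoxybenzyl)thiomorpholine-3,5-dione 1,1-dioxide A2, which carries the protected aryl group on one sulfone carbon and the chromanylmethyl group on the other. A Ramberg–Bäcklund reaction (base and a positive-halogen source) would halogenate one α-carbon, close the episulfone and expel SO2, contracting the six-membered ring to the fully protected maleimide A1.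
- Merits: the halves are joined by simple C–S alkylation, the alkene position is unambiguous, nitrogen is present before the alkene exists, and neither an organocopper step nor basic hydrolysis of a maleate is needed.
- Weak points: both α-hydrogens of A2 are flanked by sulfone and imide carbonyl, so halogenation is hard to hold to one site. The hydroxide or alkoxide medium threatens the imide and the maleimide product. The dimethoxybenzyl group on an imide nitrogen leaves only under strong acid or oxidant, which suits neither the chroman ether nor the electron-rich rings.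
- Comparison: this cut does nothing for C3, so the (S)-chromanol half would still need a sequence like the one chosen here. It competes only with steps 12–14 and is longer by thioether assembly, oxidation and N-deprotection. Its regiochemical certainty and freedom from base-induced alkene migration are real advantages; the chosen plan sets against them the preference of the cyclic anhydride and imide for the endocyclic tetrasubstituted alkene.

**Alternative 2:** Ring A and ring B are dismantled together. The precursor is the acyclic diazo enone A4, carrying the silyloxy stereocentre and a tertiary ethynyl ether. Irradiation would cause a Wolff shift to a vinylketene, which adds to the tethered ynol ether; on warming the cyclobutenone opens and the dienylketene closes to the phenol A3.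
- Merits: arene and pyran are formed in one operation with the oxygen pattern fixed by connectivity, so no catechol differentiation is needed.
- Weak points: the stereocentre must already be in A4, so a separate asymmetric synthesis is still required. Ethynyl ethers of tertiary alcohols are hard to make and lose ketene by a retro-ene path on the warming that the electrocyclic steps need. A3 ends as a C7 phenol, so the linking carbon must then be added by triflation and a further C–C coupling.
- Comparison: it is elegant in ring construction but clearly longer and thermally fragile. The chosen plan buys ring A with its carbon substituent and spends its key step on the stereocentre.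

**Alternative 3:** C3–C4 and O1–C2 are cut. The quinone methide released from the hydroxybenzyl alcohol A6 by a chiral phosphoric acid would add the alkenylboronate A7 in a formal [4+2] process, closing ring B and setting C3 to give the chromanyl boronate A5, which oxidation would convert into 12.
- Merits: this is the shortest route to 12. It needs no phenol protection, no organolithium and no separate ring closure, and in step economy it beats the chosen plan by about four steps.
- Weak points: the quinone methide is unsubstituted at its methylene and so prone to oligomerise. Its formation is disfavoured by the ester para to the benzylic carbon. A7 is a weak nucleophile. The acid would have to control the face of the alkene partner and not that of the quinone methide, for which there is no close precedent.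
- Comparison: the chosen plan is longer but rests its stereocentre on a catalytic asymmetric reaction known for this substrate class.

Key step: step 4

Assumption: the (Rp,Rp) enantiomer of the MandyPhos ligand (a 1,1'-bis[bis(4-methoxy-3,5-dimethylphenyl)phosphino]-2,2'-bis[α-(dimethylamino)benzyl]ferrocene) is taken to give the (S)-boronate 8; if correlation at the stage of 12 shows the opposite sense, the (Sp,Sp) ligand is used with no other change.

## Route

Step 1
Reactants: 1 methyl 3,4-dihydroxybenzoate
Product: 2 methyl 3-hydroxy-4-(trifluoromethylsulfonyloxy)benzoate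
Conditions: PhNTf2 (1.0 equiv), K2CO3 (1.0 equiv), DMF, 0 °C to rt
Reagents that add atoms: N-phenylbis(trifluoromethanesulfonimide), O=S(=O)(N(c1ccccc1)S(=O)(=O)C(F)(F)F)C(F)(F)F
Why: Phenol triflation with a mild triflyl donor; one equivalent of carbonate should give mainly the phenoxide of the more acidic 4-hydroxyl (para to the ester), the same bias that underlies the 4-O-selective alkylation of this catechol.

Step 2
Reactants: 2 methyl 3-hydroxy-4-(trifluoromethylsulfonyloxy)benzoate
Product: 3 methyl 3-(tert-butyldimethylsilyloxy)-4-(trifluoromethylsulfonyloxy)benzoate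
Conditions: TBSCl, imidazole, CH2Cl2, rt
Reagents that add atoms: tert-butyldimethylsilyl chloride, CC(C)(C)[Si](C)(C)Cl
Why: Standard silylation of the remaining phenol; installing the triflate first leaves no free neighbouring phenoxide to which the silyl group could migrate.

Step 3
Reactants: 4 tetravinylstannane
Product: 5 vinyllithium
Conditions: n-BuLi (4 equiv), pentane, rt; solid filtered and washed under argon, then dissolved in THF and titrated
Reagents that add atoms: n-butyllithium, [Li]CCCC
Why: Tin–lithium exchange driven by precipitation of vinyllithium from pentane; the reagent is obtained free of lithium halide, which would otherwise block the cationic palladium intermediate of step 4.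

Step 4
Reactants: 6 isopropenylboronic acid pinacol ester; 5 vinyllithium; 3 methyl 3-(tert-butyldimethylsilyloxy)-4-(trifluoromethylsulfonyloxy)benzoate
Product: 8 methyl (S)-3-(tert-butyldimethylsilyloxy)-4-[3-methyl-2-(4,4,5,5-tetramethyl-1,3,2-dioxaborolan-2-yl)but-3-enyl]benzoate, via lithium isopropenyl(vinyl)borate complex 7 (not isolated)
Conditions: 6, 5 (1.0 equiv), THF, 0 °C to rt; then 3, Pd(OAc)2 (2 mol %), (Rp,Rp)-MandyPhos (2.4 mol %), THF, 60 °C
Reagents that add atoms: none
Why: Ate complex 7 is preformed from 6 and 5; oxidative addition of triflate 3 to zerovalent palladium (formed from Pd(OAc)2 and the diphosphine) gives a cationic arylpalladium species that binds the unsubstituted vinyl group of 7. The bound alkene triggers a 1,2-shift of the isopropenyl group from boron to the internal vinyl carbon anti to palladium (C2–C3), and reductive elimination from the resulting alkyl(aryl)palladium joins the terminal carbon to the arene (C4–C4a) and returns zerovalent palladium. The closest known reaction type is the enantioselective palladium-catalysed conjunctive cross-coupling of bis(alkenyl)boronate complexes with aryl triflates, which gives secondary allylic boronates. No ring is closed. The C3 stereocentre is set by the chiral diphosphine, which selects the face of the bound vinyl group on which migration occurs. The step needs vinyl as acceptor and isopropenyl as migrating group, which is secured because the less substituted alkene is the better ligand for palladium and the α-substituted alkenyl group is a good migrating group. It also needs the metallate shift to outrun direct Suzuki-type transfer, which the wide-bite-angle ligand and the halide-free medium favour. The ortho silyloxy group slows oxidative addition, but the para ester makes the triflate electron-poor and compensates.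

Step 5
Reactants: 8 methyl (S)-3-(tert-butyldimethylsilyloxy)-4-[3-methyl-2-(4,4,5,5-tetramethyl-1,3,2-dioxaborolan-2-yl)but-3-enyl]benzoate
Product: 9 methyl (S)-3-(tert-butyldimethylsilyloxy)-4-(2-hydroxy-3-methylbut-3-enyl)benzoate
Conditions: NaBO3·4H2O, THF/H2O (1:1), rt
Reagents that add atoms: sodium perborate, [Na+].[Na+].O[B-]1(O)OO[B-](O)(O)OO1
Why: Boronate oxidation by 1,2-migration of carbon from boron to oxygen, which proceeds with retention, so (S)-C–B becomes (S)-C–O; the mildly basic perborate should spare the methyl ester, and any phenol 10 formed by partial desilylation converges in step 6.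

Step 6
Reactants: 9 methyl (S)-3-(tert-butyldimethylsilyloxy)-4-(2-hydroxy-3-methylbut-3-enyl)benzoate
Product: 10 methyl (S)-3-hydroxy-4-(2-hydroxy-3-methylbut-3-enyl)benzoate
Conditions: Bu4NF (1.1 equiv), AcOH (1.1 equiv), THF, 0 °C
Reagents that add atoms: none
Why: Fluoride cleavage of an aryl silyl ether; buffering with acetic acid keeps the medium near neutral so that ester and allylic alcohol are untouched.

Step 7
Reactants: 10 methyl (S)-3-hydroxy-4-(2-hydroxy-3-methylbut-3-enyl)benzoate
Product: 12 methyl (S)-3-hydroxy-2,2-dimethylchroman-7-carboxylate, via organomercurial 11 (not isolated)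
Conditions: Hg(OAc)2 (1.05 equiv), THF, 0 °C to rt; then NaBH4, 1 M NaOH, 0 °C
Reagents that add atoms: none
Why: Intramolecular oxymercuration–demercuration: the phenol attacks the mercurinium ion at the tertiary carbon (Markovnikov, 6-exo-trig), closing ring B without a free cation that could trigger hydride shift from C3. Reductive demercuration turns the CH2Hg group into the second methyl group, so the transient C2 centre of 11 disappears and C3 is untouched.

Step 8
Reactants: 12 methyl (S)-3-hydroxy-2,2-dimethylchroman-7-carboxylate
Product: 13 methyl (S)-3-(methoxymethoxy)-2,2-dimethylchroman-7-carboxylate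
Conditions: MOMCl, i-Pr2NEt, Bu4NI (cat.), CH2Cl2, 0 to 40 °C
Reagents that add atoms: chloromethyl methyl ether, COCCl
Why: Acetal protection of a hindered secondary alcohol with a small, reactive electrophile; the ether is inert to the hydride, organocopper and hydroxide steps that follow.

Step 9
Reactants: 13 methyl (S)-3-(methoxymethoxy)-2,2-dimethylchroman-7-carboxylate
Product: 14 [(S)-3-(methoxymethoxy)-2,2-dimethylchroman-7-yl]methanol
Conditions: LiAlH4, THF, 0 °C
Reagents that add atoms: none
Why: Hydride reduction of an aryl ester to the benzylic alcohol; no other reducible group is present.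

Step 10
Reactants: 14 [(S)-3-(methoxymethoxy)-2,2-dimethylchroman-7-yl]methanol
Product: 15 (S)-7-(bromomethyl)-3-(methoxymethoxy)-2,2-dimethylchroman
Conditions: CBr4, PPh3, CH2Cl2, 0 °C
Reagents that add atoms: carbon tetrabromide, BrC(Br)(Br)Br
Why: Appel bromination of a primary benzylic alcohol under near-neutral conditions that an acetal tolerates.

Step 11
Reactants: 16 4-bromophenol
Product: 17 1-bromo-4-(methoxymethoxy)benzene
Conditions: MOMCl, i-Pr2NEt, CH2Cl2, 0 °C to rt
Reagents that add atoms: chloromethyl methyl ether, COCCl
Why: Acetal protection of the phenol; the group withstands magnesium insertion and is removed at the end together with the carbinol acetal.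

Step 12
Reactants: 17 1-bromo-4-(methoxymethoxy)benzene; 18 dimethyl acetylenedicarboxylate; 15 (S)-7-(bromomethyl)-3-(methoxymethoxy)-2,2-dimethylchroman
Product: 22 dimethyl (Z)-2-[4-(methoxymethoxy)phenyl]-3-{[(S)-3-(methoxymethoxy)-2,2-dimethylchroman-7-yl]methyl}but-2-enedioate, via arylmagnesium bromide 19 (not isolated), via arylcopper reagent 20 (not isolated), via vinylcopper adduct 21 (not isolated)
Conditions: 17, Mg, THF, 40 °C; CuBr·SMe2, THF, −40 °C; 18, −78 °C; then 15 (limiting, 0.5 equiv relative to 18), HMPA, −78 °C to rt
Reagents that add atoms: none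
Why: Tandem carbocupration–alkylation of an acetylenedicarboxylate: the arylcopper reagent adds syn across the alkyne, and the vinylcopper species is alkylated with retention by the reactive benzylic bromide in the presence of HMPA, placing both esters cis. The vinylcopper is used in excess so that the valuable bromide 15 is consumed.

Step 13
Reactants: 22 dimethyl (Z)-2-[4-(methoxymethoxy)phenyl]-3-{[(S)-3-(methoxymethoxy)-2,2-dimethylchroman-7-yl]methyl}but-2-enedioate
Product: 24 3-[4-(methoxymethoxy)phenyl]-4-{[(S)-3-(methoxymethoxy)-2,2-dimethylchroman-7-yl]methyl}furan-2,5-dione, via maleic diacid 23 (not isolated)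
Conditions: LiOH, THF/MeOH/H2O, 50 °C; then 1 M HCl to pH 2, 0 °C to rt; toluene azeotrope
Reagents that add atoms: lithium hydroxide, [Li+].[OH-]
Why: Saponification followed by spontaneous cyclodehydration, which is characteristic of 2,3-disubstituted maleic acids on acidification. Ring closure also corrects any trans-diester from step 12 and favours the endocyclic tetrasubstituted alkene.

Step 14
Reactants: 24 3-[4-(methoxymethoxy)phenyl]-4-{[(S)-3-(methoxymethoxy)-2,2-dimethylchroman-7-yl]methyl}furan-2,5-dione
Product: 25 3-[4-(methoxymethoxy)phenyl]-4-{[(S)-3-(methoxymethoxy)-2,2-dimethylchroman-7-yl]methyl}-1H-pyrrole-2,5-dione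
Conditions: (Me3Si)2NH, MeOH, DMF, rt
Reagents that add atoms: hexamethyldisilazane, C[Si](C)(C)N[Si](C)(C)C
Why: Conversion of a maleic anhydride into the NH maleimide by ammonia generated in situ from the disilazane and methanol; ring opening to the amide acid and silyl-assisted reclosure occur at room temperature without acid or strong base, so the acetals and the alkene position are safe.

Step 15
Reactants: 25 3-[4-(methoxymethoxy)phenyl]-4-{[(S)-3-(methoxymethoxy)-2,2-dimethylchroman-7-yl]methyl}-1H-pyrrole-2,5-dione
Product: 26 asperimide C, 3-(4-hydroxyphenyl)-4-{[(S)-3-hydroxy-2,2-dimethylchroman-7-yl]methyl}-1H-pyrrole-2,5-dione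
Conditions: 3 M HCl, MeOH, 50 °C
Reagents that add atoms: none
Why: Acid-catalysed acetal exchange removes both methoxymethyl groups in one operation; the maleimide and the chroman ether are stable to dilute acid at this temperature and C3 is not ionisable, so its configuration is kept.

## Compound list

1 | methyl 3,4-dihydroxybenzoate | COC(=O)c1ccc(O)c(O)c1 | starting material
2 | methyl 3-hydroxy-4-(trifluoromethylsulfonyloxy)benzoate | COC(=O)c1ccc(OS(=O)(=O)C(F)(F)F)c(O)c1 | intermediate
3 | methyl 3-(tert-butyldimethylsilyloxy)-4-(trifluoromethylsulfonyloxy)benzoate | COC(=O)c1ccc(OS(=O)(=O)C(F)(F)F)c(O[Si](C)(C)C(C)(C)C)c1 | intermediate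
4 | tetravinylstannane | C=C[Sn](C=C)(C=C)C=C | starting material
5 | vinyllithium | [Li]C=C | intermediate
6 | isopropenylboronic acid pinacol ester | CC(=C)B1OC(C)(C)C(C)(C)O1 | starting material
7 | lithium isopropenyl(vinyl)(pinacolato)borate | [Li+].C=C[B-]1(C(C)=C)OC(C)(C)C(C)(C)O1 | intermediate
8 | methyl (S)-3-(tert-butyldimethylsilyloxy)-4-[3-methyl-2-(4,4,5,5-tetramethyl-1,3,2-dioxaborolan-2-yl)but-3-enyl]benzoate | COC(=O)c1ccc(C[C@@H](C(C)=C)B2OC(C)(C)C(C)(C)O2)c(O[Si](C)(C)C(C)(C)C)c1 | intermediate
9 | methyl (S)-3-(tert-butyldimethylsilyloxy)-4-(2-hydroxy-3-methylbut-3-enyl)benzoate | COC(=O)c1ccc(C[C@@H](C(C)=C)O)c(O[Si](C)(C)C(C)(C)C)c1 | intermediate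
10 | methyl (S)-3-hydroxy-4-(2-hydroxy-3-methylbut-3-enyl)benzoate | COC(=O)c1ccc(C[C@@H](C(C)=C)O)c(O)c1 | intermediate
11 | methyl (3S)-2-[(acetoxymercurio)methyl]-3-hydroxy-2-methylchroman-7-carboxylate (both C2 epimers) | CC1(C[Hg]OC(C)=O)Oc2cc(C(=O)OC)ccc2C[C@@H]1O | intermediate
12 | methyl (S)-3-hydroxy-2,2-dimethylchroman-7-carboxylate | CC1(C)Oc2cc(C(=O)OC)ccc2C[C@@H]1O | intermediate
13 | methyl (S)-3-(methoxymethoxy)-2,2-dimethylchroman-7-carboxylate | CC1(C)Oc2cc(C(=O)OC)ccc2C[C@@H]1OCOC | intermediate
14 | [(S)-3-(methoxymethoxy)-2,2-dimethylchroman-7-yl]methanol | CC1(C)Oc2cc(CO)ccc2C[C@@H]1OCOC | intermediate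
15 | (S)-7-(bromomethyl)-3-(methoxymethoxy)-2,2-dimethylchroman | CC1(C)Oc2cc(CBr)ccc2C[C@@H]1OCOC | intermediate
16 | 4-bromophenol | Oc1ccc(Br)cc1 | starting material
17 | 1-bromo-4-(methoxymethoxy)benzene | COCOc1ccc(Br)cc1 | intermediate
18 | dimethyl acetylenedicarboxylate | COC(=O)C#CC(=O)OC | starting material
19 | 4-(methoxymethoxy)phenylmagnesium bromide | COCOc1ccc([Mg]Br)cc1 | intermediate
20 | 4-(methoxymethoxy)phenylcopper (as its magnesium bromide–dimethyl sulfide complex) | COCOc1ccc([Cu])cc1 | intermediate
21 | dimethyl 2-cuprio-3-[4-(methoxymethoxy)phenyl]but-2-enedioate (ester groups cis, copper cis to the aryl group) | COC(=O)/C([Cu])=C(\C(=O)OC)c1ccc(OCOC)cc1 | intermediate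
22 | dimethyl (Z)-2-[4-(methoxymethoxy)phenyl]-3-{[(S)-3-(methoxymethoxy)-2,2-dimethylchroman-7-yl]methyl}but-2-enedioate | CC1(C)Oc2cc(C/C(C(=O)OC)=C(/C(=O)OC)c3ccc(OCOC)cc3)ccc2C[C@@H]1OCOC | intermediate
23 | (Z)-2-[4-(methoxymethoxy)phenyl]-3-{[(S)-3-(methoxymethoxy)-2,2-dimethylchroman-7-yl]methyl}but-2-enedioic acid | CC1(C)Oc2cc(C/C(C(=O)O)=C(/C(=O)O)c3ccc(OCOC)cc3)ccc2C[C@@H]1OCOC | intermediate
24 | 3-[4-(methoxymethoxy)phenyl]-4-{[(S)-3-(methoxymethoxy)-2,2-dimethylchroman-7-yl]methyl}furan-2,5-dione | CC1(C)Oc2cc(CC3=C(c4ccc(OCOC)cc4)C(=O)OC3=O)ccc2C[C@@H]1OCOC | intermediate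
25 | 3-[4-(methoxymethoxy)phenyl]-4-{[(S)-3-(methoxymethoxy)-2,2-dimethylchroman-7-yl]methyl}-1H-pyrrole-2,5-dione | CC1(C)Oc2cc(CC3=C(c4ccc(OCOC)cc4)C(=O)NC3=O)ccc2C[C@@H]1OCOC | intermediate
26 | asperimide C, 3-(4-hydroxyphenyl)-4-{[(S)-3-hydroxy-2,2-dimethylchroman-7-yl]methyl}-1H-pyrrole-2,5-dione | CC1(C)Oc2cc(CC3=C(c4ccc(O)cc4)C(=O)NC3=O)ccc2C[C@@H]1O | target

## Step count and risks

Total: 15 steps. Longest linear sequence: 13 steps (1, 2, 4 to 10, 12 to 15, counted from 1).

**Step 4 (key step).** The bulky ortho silyloxy group may slow oxidative addition and binding of the ate complex, so that direct Suzuki-type transfer of an alkenyl group or erosion of facial selectivity competes with the metallate shift. Residual halide would have the same effect.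
Fallback, from 3 back to 12: Stille coupling of 3 with tributyl(3-methylbut-2-enyl)stannane (Pd(PPh3)4, LiCl, DMF, 90 °C) would give methyl 3-(tert-butyldimethylsilyloxy)-4-(3-methylbut-2-enyl)benzoate F1. Shi epoxidation of the trisubstituted alkene (KHSO5, K2CO3 buffer, 0 °C) with the L-fructose-derived enantiomer of the ketone catalyst, expected by analogy to deliver the (S)-epoxide, would give methyl 3-(tert-butyldimethylsilyloxy)-4-{[(S)-3,3-dimethyloxiran-2-yl]methyl}benzoate F2. Buffered fluoride desilylation would release methyl 4-{[(S)-3,3-dimethyloxiran-2-yl]methyl}-3-hydroxybenzoate F3, and camphorsulfonic acid in CH2Cl2 would open the epoxide 6-endo at the tertiary carbon with retention at C3. The route is rejoined at 12, bypassing 8 to 11.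

**Step 12.** Alkylation of the vinylcopper adduct by the benzylic bromide may be slower than its decomposition or its cis–trans equilibration through the allenoate form on warming, and homocoupling of the bromide may consume the valuable fragment.
Fallback, from 15 back to 22, with reversed polarity at the benzylic carbon: the vinylcopper adduct 21 is quenched with iodine at −78 °C to give dimethyl (E)-2-iodo-3-[4-(methoxymethoxy)phenyl]but-2-enedioate F4 (ester groups cis). Bromide 15 is converted by Zn dust and LiCl in THF into {[(S)-3-(methoxymethoxy)-2,2-dimethylchroman-7-yl]methyl}zinc bromide F5, and Negishi coupling of F4 with F5 (Pd(PPh3)4, THF, rt) should give 22.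

**Step 1.** Incomplete discrimination between the two hydroxyl groups, or over-reaction to the bis-triflate, would give a mixture that is hard to separate and would place the triflate at the wrong position.
Fallback, from 1 back to 3: the established 4-O-selective benzylation of 1 (BnBr, K2CO3, DMF) gives methyl 4-(benzyloxy)-3-hydroxybenzoate F6. Silylation gives methyl 4-(benzyloxy)-3-(tert-butyldimethylsilyloxy)benzoate F7. Hydrogenolysis (H2, Pd on carbon, EtOAc) gives methyl 3-(tert-butyldimethylsilyloxy)-4-hydroxybenzoate F8. Triflation with Tf2O and pyridine at −78 °C, cold enough to suppress silyl migration, gives 3.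

**Step 7.** Reversion of the oxymercuration during borohydride reduction (loss of the phenoxide from the β-oxygenated radical or mercurial) or competing mercuration of the phenol ring would return open-chain material or give ring-metalated by-products.
Fallback, from 10 back to 12: iodoetherification (I2, NaHCO3, MeCN, 0 °C) closes the same 6-exo ring to give methyl (3S)-3-hydroxy-2-(iodomethyl)-2-methylchroman-7-carboxylate F9 as a mixture of C2 epimers, and radical deiodination (Bu3SnH, AIBN, toluene, 80 °C) converges both epimers on 12.

**Step 13.** Under hydroxide the benzylic CH2 next to the maleate may be deprotonated and the alkene may move into conjugation with ring A, giving a benzylidene succinate that does not close cleanly to 24.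
Fallback, from 15 to 26, avoiding base: step 12 is run with di-tert-butyl acetylenedicarboxylate in place of 18 to give di-tert-butyl (Z)-2-[4-(methoxymethoxy)phenyl]-3-{[(S)-3-(methoxymethoxy)-2,2-dimethylchroman-7-yl]methyl}but-2-enedioate F10. Aqueous CF3CO2H in CH2Cl2 then cleaves both tert-butyl esters and both acetals and closes the ring to 3-(4-hydroxyphenyl)-4-{[(S)-3-hydroxy-2,2-dimethylchroman-7-yl]methyl}furan-2,5-dione F11. Treatment of F11 with (Me3Si)2NH and MeOH in DMF gives 26 directly, bypassing 22 to 25.

## Further compounds

F1 | step 4 | methyl 3-(tert-butyldimethylsilyloxy)-4-(3-methylbut-2-enyl)benzoate | COC(=O)c1ccc(CC=C(C)C)c(O[Si](C)(C)C(C)(C)C)c1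
F2 | step 4 | methyl 3-(tert-butyldimethylsilyloxy)-4-{[(S)-3,3-dimethyloxiran-2-yl]methyl}benzoate | COC(=O)c1ccc(C[C@@H]2OC2(C)C)c(O[Si](C)(C)C(C)(C)C)c1
F3 | step 4 | methyl 4-{[(S)-3,3-dimethyloxiran-2-yl]methyl}-3-hydroxybenzoate | COC(=O)c1ccc(C[C@@H]2OC2(C)C)c(O)c1
F4 | step 12 | dimethyl (E)-2-iodo-3-[4-(methoxymethoxy)phenyl]but-2-enedioate | COC(=O)/C(I)=C(\C(=O)OC)c1ccc(OCOC)cc1
F5 | step 12 | {[(S)-3-(methoxymethoxy)-2,2-dimethylchroman-7-yl]methyl}zinc bromide | CC1(C)Oc2cc(C[Zn]Br)ccc2C[C@@H]1OCOC
F6 | step 1 | methyl 4-(benzyloxy)-3-hydroxybenzoate | COC(=O)c1ccc(OCc2ccccc2)c(O)c1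
F7 | step 1 | methyl 4-(benzyloxy)-3-(tert-butyldimethylsilyloxy)benzoate | COC(=O)c1ccc(OCc2ccccc2)c(O[Si](C)(C)C(C)(C)C)c1
F8 | step 1 | methyl 3-(tert-butyldimethylsilyloxy)-4-hydroxybenzoate | COC(=O)c1ccc(O)c(O[Si](C)(C)C(C)(C)C)c1
F9 | step 7 | methyl (3S)-3-hydroxy-2-(iodomethyl)-2-methylchroman-7-carboxylate | CC1(CI)Oc2cc(C(=O)OC)ccc2C[C@@H]1O
F10 | step 13 | di-tert-butyl (Z)-2-[4-(methoxymethoxy)phenyl]-3-{[(S)-3-(methoxymethoxy)-2,2-dimethylchroman-7-yl]methyl}but-2-enedioate | CC1(C)Oc2cc(C/C(C(=O)OC(C)(C)C)=C(/C(=O)OC(C)(C)C)c3ccc(OCOC)cc3)ccc2C[C@@H]1OCOC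
F11 | step 13 | 3-(4-hydroxyphenyl)-4-{[(S)-3-hydroxy-2,2-dimethylchroman-7-yl]methyl}furan-2,5-dione | CC1(C)Oc2cc(CC3=C(c4ccc(O)cc4)C(=O)OC3=O)ccc2C[C@@H]1O
A1 | alternative 1 | 1-(2,4-dimethoxybenzyl)-3-[4-(methoxymethoxy)phenyl]-4-{[(S)-3-(methoxymethoxy)-2,2-dimethylchroman-7-yl]methyl}pyrrole-2,5-dione | CC1(C)Oc2cc(CC3=C(c4ccc(OCOC)cc4)C(=O)N(Cc4ccc(OC)cc4OC)C3=O)ccc2C[C@@H]1OCOC
A2 | alternative 1 | 4-(2,4-dimethoxybenzyl)-2-[4-(methoxymethoxy)phenyl]-6-{[(S)-3-(methoxymethoxy)-2,2-dimethylchroman-7-yl]methyl}thiomorpholine-3,5-dione 1,1-dioxide | CC1(C)Oc2cc(CC3C(=O)N(Cc4ccc(OC)cc4OC)C(=O)C(c4ccc(OCOC)cc4)S3(=O)=O)ccc2C[C@@H]1OCOC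
A3 | alternative 2 | (S)-3-(tert-butyldimethylsilyloxy)-2,2-dimethylchroman-7-ol | CC1(C)Oc2cc(O)ccc2C[C@@H]1O[Si](C)(C)C(C)(C)C
A4 | alternative 2 | (S)-6-(tert-butyldimethylsilyloxy)-4-diazo-7-(ethynyloxy)-7-methyloct-1-en-3-one | C=CC(=O)C(=[N+]=[N-])C[C@@H](C(C)(C)OC#C)O[Si](C)(C)C(C)(C)C
A5 | alternative 3 | methyl (S)-2,2-dimethyl-3-(4,4,5,5-tetramethyl-1,3,2-dioxaborolan-2-yl)chroman-7-carboxylate | CC1(C)Oc2cc(C(=O)OC)ccc2C[C@@H]1B3OC(C)(C)C(C)(C)O3
A6 | alternative 3 | methyl 3-hydroxy-4-(hydroxymethyl)benzoate | COC(=O)c1ccc(CO)c(O)c1
A7 | alternative 3 | 2-methylprop-1-enylboronic acid pinacol ester | CC(C)=CB1OC(C)(C)C(C)(C)O1
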